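**Retrosynthetic overview**
Rings: A = catechol ring with its aryloxy group meta to its CH2; B = para-phenylene; C = catechol ring with its aryloxy group ortho to its CH2; D = ortho-phenylene without hydroxyls.
Enabling feature: ring D has four contiguous unsubstituted CH carbons and two adjacent substituted carbons, one bonded to the ring C oxygen and one to the CH2CH2 bridge to ring A. This matches an alkynyl ether C≡C joined to the C3–C6 (C4H4) unit of 2H-pyran-2-one after CO2 loss.
Disconnections, backwards: four O–CH3 bonds (BBr3); the ring A O–ring B aryl carbon bond (intramolecular Ullmann); ring D (pyrone/ynol ether [4+2], then loss of CO2); the O–C(sp) bond (copper coupling of bibenzyl phenol 6 with gem-dibromoalkene 12); two Wittig olefinations.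
Order of ring formation: rings A, B and C are purchased, ring D is built in step 10, and the macrocycle (17-membered by the shortest path) is closed in step 12.

Key step: step 10

Remark: the target has no stereocentre and the macrocycle is taken as conformationally mobile, so no stereocontrol is planned. Stilbene 5 is carried on as an E/Z mixture because both isomers converge on 6.

**Step 1**
Reactants: 1 4-bromobenzyl bromide
Product: 2 (4-bromobenzyl)triphenylphosphonium bromide
Conditions: PPh3, toluene, reflux
Reagents that add atoms: triphenylphosphine, c1ccc(cc1)P(c1ccccc1)c1ccccc1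
Why: SN2 quaternisation of the phosphine by the benzylic bromide (phosphonium salt formation), with the aryl C–Br bond inert to a neutral phosphine.

**Step 2**
Reactants: 2 (4-bromobenzyl)triphenylphosphonium bromide; 3 2-hydroxy-3,4-dimethoxybenzaldehyde
Product: 5 6-[2-(4-bromophenyl)ethenyl]-2,3-dimethoxyphenol (E/Z mixture), via phosphonium ylide 4 (not isolated)
Conditions: KOtBu (2.3 equiv), THF, 0 °C to rt; then 1 M HCl
Reagents that add atoms: none
Why: Wittig olefination with a semi-stabilised benzylic ylide, in which the extra base holds the ortho-phenol as its phenoxide (slower addition, but still productive) and the alkene geometry does not matter because step 3 removes it.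

**Step 3**
Reactants: 5 6-[2-(4-bromophenyl)ethenyl]-2,3-dimethoxyphenol
Product: 6 6-[2-(4-bromophenyl)ethyl]-2,3-dimethoxyphenol (ring B–C bibenzyl phenol)
Conditions: TsNHNH2, NaOAc, THF/H2O, reflux
Reagents that add atoms: none
Why: Diimide reduction (concerted syn hydrogen transfer from HN=NH made in the flask) saturates the stilbene C=C without the hydrodebromination that catalytic hydrogenation over palladium would risk.

**Step 4**
Reactants: 7 3-hydroxy-4,5-dimethoxybenzaldehyde
Product: 8 3,4-dimethoxy-5-(methoxymethoxy)benzaldehyde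
Conditions: MOMCl, iPr2NEt, CH2Cl2, 0 °C to rt
Reagents that add atoms: chloromethyl methyl ether (MOMCl), COCCl
Why: O-alkylation of the phenol (MOM acetal formation) gives a group that tolerates ylides, hydride, base, copper and neutral heating and can later be removed without touching the methyl ethers.

**Step 5**
Reactants: 8 3,4-dimethoxy-5-(methoxymethoxy)benzaldehyde
Product: 9 ethyl (E)-3-[3,4-dimethoxy-5-(methoxymethoxy)phenyl]prop-2-enoate
Conditions: Ph3P=CHCO2Et, toluene, 80 °C
Reagents that add atoms: ethyl (triphenylphosphoranylidene)acetate, CCOC(=O)C=P(c1ccccc1)(c1ccccc1)c1ccccc1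
Why: Wittig olefination with a stabilised ylide, which needs no added base and is E-selective.

**Step 6**
Reactants: 9 ethyl (E)-3-[3,4-dimethoxy-5-(methoxymethoxy)phenyl]prop-2-enoate
Product: 10 ethyl 3-[3,4-dimethoxy-5-(methoxymethoxy)phenyl]propanoate
Conditions: H2 (1 atm), 10% Pd/C, EtOAc, rt
Reagents that add atoms: none
Why: Heterogeneous catalytic hydrogenation of the conjugated alkene, with the aryl ethers and the MOM acetal inert and no benzylic C–O bond open to hydrogenolysis.

**Step 7**
Reactants: 10 ethyl 3-[3,4-dimethoxy-5-(methoxymethoxy)phenyl]propanoate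
Product: 11 3-[3,4-dimethoxy-5-(methoxymethoxy)phenyl]propanal
Conditions: DIBAL-H (1.05 equiv), CH2Cl2, −78 °C; aq. Rochelle salt
Reagents that add atoms: none
Why: Partial ester reduction with DIBAL-H, in which the tetrahedral aluminium hemiacetal persists at −78 °C and collapses to the aldehyde only on quench.

**Step 8**
Reactants: 11 3-[3,4-dimethoxy-5-(methoxymethoxy)phenyl]propanal
Product: 12 5-(4,4-dibromobut-3-en-1-yl)-1,2-dimethoxy-3-(methoxymethoxy)benzene
Conditions: CBr4, PPh3, Et3N, CH2Cl2, 0 °C
Reagents that add atoms: carbon tetrabromide, BrC(Br)(Br)Br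
Why: Ramirez gem-dibromoolefination (first stage of the Corey–Fuchs sequence), a Wittig-type reaction of Ph3P=CBr2, with Et3N buffering the acidic phosphorus bromide so that the MOM acetal survives.

**Step 9**
Reactants: 6 6-[2-(4-bromophenyl)ethyl]-2,3-dimethoxyphenol; 12 5-(4,4-dibromobut-3-en-1-yl)-1,2-dimethoxy-3-(methoxymethoxy)benzene
Product: 14 1-[2-(4-bromophenyl)ethyl]-2-({4-[3,4-dimethoxy-5-(methoxymethoxy)phenyl]but-1-yn-1-yl}oxy)-3,4-dimethoxybenzene (aryl alkynyl ether), via bromo enol ether 13 (not isolated)
Conditions: CuI (10 mol %), 2,2'-bipyridine (20 mol %), K3PO4, toluene, 110 °C; then KOtBu, 1,4-dioxane, rt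
Reagents that add atoms: none
Why: Copper-catalysed Ullmann-type vinylic C–O coupling of a phenol with a 1,1-dibromoalkene engages the reactive C–Br bond trans to the chain far faster than the unactivated ring B aryl bromide, and the resulting (Z)-α-bromo enol ether has H and Br anti, so KOtBu completes an E2 dehydrobromination to the ynol ether.

**Step 10**
Reactants: 14 aryl alkynyl ether; 15 2H-pyran-2-one
Product: 17 1-[2-(4-bromophenyl)ethyl]-2-(2-{2-[3,4-dimethoxy-5-(methoxymethoxy)phenyl]ethyl}phenoxy)-3,4-dimethoxybenzene (seco-macrocycle with ring D), via bicyclic lactone 16 (not isolated)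
Conditions: 15 (10 equiv, freshly distilled), BHT and 2,6-di-tert-butyl-4-methylpyridine (cat.), dry mesitylene, sealed tube, Ar, 190–200 °C
Reagents that add atoms: none
Why: Proposed new method: the C≡C of 14, made electron-rich by the aryloxy oxygen, should add across C3 and C6 of the electron-poor diene 15 in an inverse-electron-demand [4+2] cycloaddition, with the nucleophilic alkyl-bearing carbon bonding to C6 and the oxygen-bearing carbon to C3, to give the 2-oxabicyclo[2.2.2]octa-5,7-dien-3-one 16, which expels CO2 by retro-[4+2] at this temperature and so delivers ring D aromatic without an oxidant. The closest known reaction type is the thermal 2-pyrone–alkyne Diels–Alder/decarboxylation benzannulation, established for alkynyl boronates, stannanes, silanes, acetylenic esters and ynamines but not for an internal aryl alkynyl ether. Ring D is closed in the intermolecular cycloaddition mode, both new C–C bonds forming in one event, and the two bridgehead stereocentres of 16 are transient and disappear with CO2, so no stereocontrol is required. Regiochemistry is immaterial because C3–C6 of 15 all end as CH and either orientation collapses to 17. The step needs chemoselectivity for the alkyne and thermal survival of the ynol ether: the O-aryl group has no O–C–C–H unit for retro-ene ketene formation, both ortho positions of ring C are occupied so cyclisation to a benzofuran is blocked, the hindered pyridine removes trace acid that would hydrate the ynol ether or cleave the MOM group, and the arenes and the aryl bromide are inert to neutral heating. The large excess of 15 offsets the low reactivity of a hindered internal alkyne and any slow thermal loss of the pyrone.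

**Step 11**
Reactants: 17 seco-macrocycle MOM ether
Product: 18 5-[2-(2-{6-[2-(4-bromophenyl)ethyl]-2,3-dimethoxyphenoxy}phenyl)ethyl]-2,3-dimethoxyphenol
Conditions: conc. HCl (cat.), MeOH/THF, 50 °C
Reagents that add atoms: none
Why: Acid-catalysed acetal exchange removes the MOM group selectively, since methyl ethers, diaryl ether and aryl bromide do not react with dilute acid.

**Step 12**
Reactants: 18 bromo phenol
Product: 19 tetra-O-methyl ether of the target macrocycle
Conditions: CuI (30 mol %), N,N-dimethylglycine, Cs2CO3, 1,4-dioxane, 110 °C, slow addition to about 2 mM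
Reagents that add atoms: none
Why: Ligand-accelerated intramolecular Ullmann diaryl ether synthesis between the only phenol (ring A) and the only aryl halide (ring B) in the molecule, with high dilution favouring ring closure over oligomerisation.

**Step 13**
Reactants: 19 tetra-O-methyl ether of the target macrocycle
Product: 20 target CNP0114693.0
Conditions: BBr3 (10 equiv), CH2Cl2, −78 °C to rt; then H2O, work-up under Ar
Reagents that add atoms: none
Why: BBr3 aryl methyl ether cleavage (bromide attacks the methyl carbon of the boron-complexed ether) frees both catechols, while the two diaryl ether linkages have no sp3 carbon to attack and persist.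

**Compound list**
1 | 4-bromobenzyl bromide | BrCc1ccc(Br)cc1 | starting material
2 | (4-bromobenzyl)triphenylphosphonium bromide | [Br-].Brc1ccc(C[P+](c2ccccc2)(c2ccccc2)c2ccccc2)cc1 | intermediate
3 | 2-hydroxy-3,4-dimethoxybenzaldehyde | COc1ccc(C=O)c(O)c1OC | starting material
4 | (4-bromobenzylidene)triphenylphosphorane (ylide, not isolated) | Brc1ccc(C=P(c2ccccc2)(c2ccccc2)c2ccccc2)cc1 | intermediate
5 | 6-[2-(4-bromophenyl)ethenyl]-2,3-dimethoxyphenol (E/Z mixture, geometry left open) | COc1ccc(C=Cc2ccc(Br)cc2)c(O)c1OC | intermediate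
6 | 6-[2-(4-bromophenyl)ethyl]-2,3-dimethoxyphenol | COc1ccc(CCc2ccc(Br)cc2)c(O)c1OC | intermediate
7 | 3-hydroxy-4,5-dimethoxybenzaldehyde | COc1cc(C=O)cc(O)c1OC | starting material
8 | 3,4-dimethoxy-5-(methoxymethoxy)benzaldehyde | COCOc1cc(C=O)cc(OC)c1OC | intermediate
9 | ethyl (E)-3-[3,4-dimethoxy-5-(methoxymethoxy)phenyl]prop-2-enoate | CCOC(=O)/C=C/c1cc(OC)c(OC)c(OCOC)c1 | intermediate
10 | ethyl 3-[3,4-dimethoxy-5-(methoxymethoxy)phenyl]propanoate | CCOC(=O)CCc1cc(OC)c(OC)c(OCOC)c1 | intermediate
11 | 3-[3,4-dimethoxy-5-(methoxymethoxy)phenyl]propanal | O=CCCc1cc(OC)c(OC)c(OCOC)c1 | intermediate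
12 | 5-(4,4-dibromobut-3-en-1-yl)-1,2-dimethoxy-3-(methoxymethoxy)benzene | BrC(Br)=CCCc1cc(OC)c(OC)c(OCOC)c1 | intermediate
13 | (Z)-1-bromo-1-aryloxybut-1-ene joining ring C oxygen to the ring A chain (bromo enol ether, not isolated) | COc1ccc(CCc2ccc(Br)cc2)c(O/C(Br)=C/CCc2cc(OC)c(OC)c(OCOC)c2)c1OC | intermediate
14 | 1-[2-(4-bromophenyl)ethyl]-2-({4-[3,4-dimethoxy-5-(methoxymethoxy)phenyl]but-1-yn-1-yl}oxy)-3,4-dimethoxybenzene | COc1ccc(CCc2ccc(Br)cc2)c(OC#CCCc2cc(OC)c(OC)c(OCOC)c2)c1OC | intermediate
15 | 2H-pyran-2-one | O=c1cccco1 | starting material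
16 | 5-aryloxy-6-(2-arylethyl)-2-oxabicyclo[2.2.2]octa-5,7-dien-3-one (racemic, one enantiomer drawn, not isolated) | O=C1O[C@@H]2C=C[C@H]1C(Oc1c(CCc3ccc(Br)cc3)ccc(OC)c1OC)=C2CCc1cc(OC)c(OC)c(OCOC)c1 | intermediate
17 | 1-[2-(4-bromophenyl)ethyl]-2-(2-{2-[3,4-dimethoxy-5-(methoxymethoxy)phenyl]ethyl}phenoxy)-3,4-dimethoxybenzene | COc1ccc(CCc2ccc(Br)cc2)c(Oc2ccccc2CCc2cc(OC)c(OC)c(OCOC)c2)c1OC | intermediate
18 | 5-[2-(2-{6-[2-(4-bromophenyl)ethyl]-2,3-dimethoxyphenoxy}phenyl)ethyl]-2,3-dimethoxyphenol | COc1ccc(CCc2ccc(Br)cc2)c(Oc2ccccc2CCc2cc(OC)c(OC)c(O)c2)c1OC | intermediate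
19 | tetra-O-methyl ether of the target macrocycle | COc1cc2cc(c1OC)Oc1ccc(cc1)CCc1ccc(OC)c(OC)c1Oc1ccccc1CC2 | intermediate
20 | CNP0114693.0 (macrocyclic bis-bibenzyl bis-catechol) | Oc1cc2cc(c1O)Oc1ccc(cc1)CCc1ccc(O)c(O)c1Oc1ccccc1CC2 | target

**Total step count:** 13
**Longest linear sequence:** 10 steps (7 → 8 → 9 → 10 → 11 → 12 → 14 → 17 → 18 → 19 → 20; steps 4–13)

**Steps most likely to fail**

1. **Step 10.**
   - Risk: the hindered internal ynol ether may react too slowly with the unactivated pyrone. Thermal decay of the alkynyl ether, or its hydration by trace water, could then overtake the cycloaddition.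
   - Fallback: this uses known chemistry, sets out from 6 (with 8 as partner) and returns at 17. It builds ring D from a purchased arene instead of by cycloaddition.
   - SNAr of the phenoxide of 6 on 2-fluorobenzaldehyde (K2CO3, DMF, 140 °C) would give 2-{6-[2-(4-bromophenyl)ethyl]-2,3-dimethoxyphenoxy}benzaldehyde F1.
   - NaBH4 in MeOH would give the benzylic alcohol F2.
   - PPh3·HBr in refluxing MeCN would convert F2 directly into the benzylic triphenylphosphonium bromide F3.
   - Wittig olefination of F3 with aldehyde 8 (K2CO3, 18-crown-6, CH2Cl2, reflux) would give the ring D–ring A stilbene F4 as an E/Z mixture.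
   - Diimide reduction of F4 as in step 3 would give 17.

2. **Step 9.**
   - Risk: C–O coupling by the doubly ortho-substituted phenol may be sluggish, arylation at the ring B bromide may compete, and KOtBu may isomerise the alkyne to an allenyl ether.
   - Fallback: this is copper-free, sets out from 10 and 6 and returns at 14.
   - Chloromethyllithium (ICH2Cl, MeLi·LiBr, THF, −78 °C) would convert ester 10 into 1-chloro-4-[3,4-dimethoxy-5-(methoxymethoxy)phenyl]butan-2-one F5.
   - Williamson etherification of 6 with F5 (K2CO3, NaI, acetone, reflux) would give the α-aryloxy ketone F6.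
   - Chelation-directed enolisation towards the aryloxy-bearing CH2 and triflation (LiHMDS, PhNTf2, THF, −78 °C) would give the (Z)-enol triflate F7.
   - The anti H/OTf pair of F7 would be eliminated with KOtBu at low temperature to give 14.

3. **Step 12.**
   - Risk: oligomerisation may compete with ring closure, and ring B may be hydrodebrominated during prolonged heating.
   - Fallback: this sets out from 17 and returns at 19, reversing the role of ring B from halide electrophile to boron partner.
   - Bromine–lithium exchange and borylation of 17 (n-BuLi, THF, −78 °C; B(OiPr)3), then 2 M HCl in THF/MeOH at 45 °C to hydrolyse the borate and the MOM ether, would give the hydroxy boronic acid F8.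
   - An intramolecular Chan–Lam coupling of F8 (Cu(OAc)2, pyridine, 4 Å molecular sieves, CH2Cl2, air, rt, high dilution) would close the same O–aryl bond at room temperature to give 19.

**Further compounds**
F1 | step 10 | 2-{6-[2-(4-bromophenyl)ethyl]-2,3-dimethoxyphenoxy}benzaldehyde | COc1ccc(CCc2ccc(Br)cc2)c(Oc2ccccc2C=O)c1OC
F2 | step 10 | (2-{6-[2-(4-bromophenyl)ethyl]-2,3-dimethoxyphenoxy}phenyl)methanol | COc1ccc(CCc2ccc(Br)cc2)c(Oc2ccccc2CO)c1OC
F3 | step 10 | (2-{6-[2-(4-bromophenyl)ethyl]-2,3-dimethoxyphenoxy}benzyl)triphenylphosphonium bromide | [Br-].COc1ccc(CCc2ccc(Br)cc2)c(Oc2ccccc2C[P+](c2ccccc2)(c2ccccc2)c2ccccc2)c1OC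
F4 | step 10 | ring D–ring A stilbene (E/Z mixture, geometry left open) | COc1ccc(CCc2ccc(Br)cc2)c(Oc2ccccc2C=Cc2cc(OC)c(OC)c(OCOC)c2)c1OC
F5 | step 9 | 1-chloro-4-[3,4-dimethoxy-5-(methoxymethoxy)phenyl]butan-2-one | ClCC(=O)CCc1cc(OC)c(OC)c(OCOC)c1
F6 | step 9 | 1-{6-[2-(4-bromophenyl)ethyl]-2,3-dimethoxyphenoxy}-4-[3,4-dimethoxy-5-(methoxymethoxy)phenyl]butan-2-one | COc1ccc(CCc2ccc(Br)cc2)c(OCC(=O)CCc2cc(OC)c(OC)c(OCOC)c2)c1OC
F7 | step 9 | (Z)-1-aryloxy-4-arylbut-1-en-2-yl trifluoromethanesulfonate | COc1ccc(CCc2ccc(Br)cc2)c(O/C=C(/CCc2cc(OC)c(OC)c(OCOC)c2)OS(=O)(=O)C(F)(F)F)c1OC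
F8 | step 12 | {4-[2-(2-{2-[2-(3-hydroxy-4,5-dimethoxyphenyl)ethyl]phenoxy}-3,4-dimethoxyphenyl)ethyl]phenyl}boronic acid | COc1ccc(CCc2ccc(B(O)O)cc2)c(Oc2ccccc2CCc2cc(OC)c(OC)c(O)c2)c1OC
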